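**Retrosynthetic overview**

1. Feature: in germacrane numbering, the lactone oxygen on C6, ring carbon C7 and the exocyclic C11(=C13H2)–C12 acrylate form a homoallylic alcohol shared by the ten-membered carbocycle (C1–C10) and the γ-lactone. This is the product pattern of a [2,3]-Wittig shift of a C6–O–C13 allyl ether.
2. Key disconnection: cut C6–C7 and join O–C13. Carbocycle and lactone then both come from the thirteen-membered α-allyloxy enone ether 26 (C5 ketone, C12 methyl ester, ring-cis C7=C11, E C1=C2); C5 is reduced and acetylated and C8 esterified afterwards.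
3. Ether 26 comes from Nozaki–Hiyama–Kishi closure at C4–C5 and oxidation. The C6–O–C13 ether comes from a Morita–Baylis–Hillman-derived allylic bromide (C11–C13 from methyl acrylate) and ethylene glycol (C5, C6). C2–C4 and C15 come from a Julia–Kocienski olefination at C1.
4. C7–C10, C14 and the C10 carbinol come from (R)-linalool. The C8 oxygen is installed by proline-catalysed α-aminoxylation, deliberately as the 8S epimer, and inverted at the end by Mitsunobu esterification with tiglic acid.
5. Ring order: thirteen-membered ether (step 16), then ten-membered carbocycle and γ-lactone in one operation (step 18).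

Key step: step 18

Remark on numbering: germacrane numbering is used throughout (C1=C2, C3, C4(=C15), C5, C6, C7 bearing C11(=C13)–C12, C8, C9, C10 bearing C14); β is the ring face carrying C14 and the C7–C11 bond.

Remark on C8: in the five-centre transition state H8 should lie in the C7=C11 plane (1,3-allylic strain with C13H2) and C6 should add anti to the C8–O bond. An 8R ether would then give the wrong C7 epimer, so the ring contraction is run on the 8S ether (8α-OSiEt3) and C8 is inverted in step 22.

Assumption: commercial (R)-(−)-linalool of high enantiomeric purity is the source of the C10 centre.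

**Route**

Step 1
Reactants: 1 (R)-(−)-linalool
Product: 2 triethyl{[(3R)-3,7-dimethylocta-1,6-dien-3-yl]oxy}silane
Conditions: TESOTf, 2,6-lutidine, CH2Cl2, −78 to 0 °C
Reagents that add atoms: triethylsilyl trifluoromethanesulfonate CC[Si](CC)(CC)OS(=O)(=O)C(F)(F)F
Why: Silyl ether formation with a silyl triflate and a hindered pyridine base silylates the tertiary allylic alcohol and masks the C10 carbinol for all later base and hydride steps without touching the stereocentre.

Step 2
Reactants: 2 triethyl{[(3R)-3,7-dimethylocta-1,6-dien-3-yl]oxy}silane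
Product: 4 (4R)-4-methyl-4-(triethylsilyloxy)hex-5-enal, via ozonide 3 (not isolated)
Conditions: O3 (1 equiv, Sudan Red 7B end-point), CH2Cl2, −78 °C; then PPh3, −78 °C to rt
Reagents that add atoms: ozone [O-][O+]=O
Why: Chemoselective ozonolysis, because ozone as an electrophilic 1,3-dipole should cleave the electron-rich trisubstituted alkene much faster than the vinyl group, which is deactivated and shielded by the adjacent silyloxy-bearing quaternary carbon, and the dye end-point limits the reaction to one equivalent before phosphine reduction of the ozonide.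

Step 3
Reactants: 4 (4R)-4-methyl-4-(triethylsilyloxy)hex-5-enal
Product: 6 (2S,4R)-4-methyl-2-(phenylaminooxy)-4-(triethylsilyloxy)hex-5-en-1-ol, via aminoxy aldehyde 5 (not isolated)
Conditions: PhNO (0.9 equiv), D-proline (20 mol%), DMSO, 20 °C; then NaBH4, EtOH, 0 °C
Reagents that add atoms: nitrosobenzene O=Nc1ccccc1
Why: Proline-catalysed enamine α-aminoxylation (O-selective nitroso aldol) followed by borohydride reduction in the same flask, in which the carboxylic acid of D-proline delivers the nitroso oxygen to one face of the E-enamine so that the C8 centre is formed 2S by catalyst control (the mirror image of the established L-proline outcome), independent of the remote C10 centre, and immediate reduction prevents epimerisation of the α-oxy aldehyde.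

Step 4
Reactants: 6 (2S,4R)-4-methyl-2-(phenylaminooxy)-4-(triethylsilyloxy)hex-5-en-1-ol
Product: 7 (2S,4R)-4-methyl-4-(triethylsilyloxy)hex-5-ene-1,2-diol
Conditions: Zn dust, AcOH, EtOH, 20 °C
Reagents that add atoms: none
Why: Reductive cleavage of the weak N–O bond by zinc in acetic acid should release the free 1,2-diol and aniline without affecting the alkene or the tertiary silyl ether.

Step 5
Reactants: 7 (2S,4R)-4-methyl-4-(triethylsilyloxy)hex-5-ene-1,2-diol
Product: 8 (3R,5S)-3-methyl-3,5,6-tris(triethylsilyloxy)hex-1-ene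
Conditions: TESCl, imidazole, DMF, 0 °C to rt
Reagents that add atoms: chlorotriethylsilane CC[Si](Cl)(CC)CC
Why: Standard silylation (silyl chloride and imidazole) of the primary and the secondary hydroxyl gives a primary silyl ether that can later be oxidised selectively.

Step 6
Reactants: 8 (3R,5S)-3-methyl-3,5,6-tris(triethylsilyloxy)hex-1-ene
Product: 10 (2R,4S)-2-methyl-2,4,5-tris(triethylsilyloxy)pentanal, via ozonide 9 (not isolated)
Conditions: O3, CH2Cl2, −78 °C; then PPh3, −78 °C to rt
Reagents that add atoms: ozone [O-][O+]=O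
Why: Ozonolysis of the only remaining alkene with phosphine reduction gives the non-enolisable α-silyloxy aldehyde at C1, so the C10 centre cannot epimerise.

Step 7
Reactants: 11 but-3-yn-1-ol
Product: 12 3-iodobut-3-en-1-ol
Conditions: NaI, Me3SiCl, H2O, MeCN, rt
Reagents that add atoms: sodium iodide [Na+].[I-]
Why: Markovnikov hydroiodination of the terminal alkyne by hydrogen iodide generated in the flask gives the 2-iodoalk-1-ene (future C4–I and C15) regioselectively.

Step 8
Reactants: 12 3-iodobut-3-en-1-ol
Product: 13 5-[(3-iodobut-3-en-1-yl)sulfanyl]-1-phenyl-1H-tetrazole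
Conditions: 1-phenyl-1H-tetrazole-5-thiol, PPh3, DIAD, THF, 0 °C to rt
Reagents that add atoms: 1-phenyl-1H-tetrazole-5-thiol Sc1nnnn1-c1ccccc1
Why: Mitsunobu thioetherification, in which the acidic tetrazole thiol displaces the alkoxyphosphonium ion of the primary alcohol by SN2.

Step 9
Reactants: 13 5-[(3-iodobut-3-en-1-yl)sulfanyl]-1-phenyl-1H-tetrazole
Product: 14 5-[(3-iodobut-3-en-1-yl)sulfonyl]-1-phenyl-1H-tetrazole
Conditions: H2O2 (30%), (NH4)6Mo7O24·4H2O (cat.), EtOH, 0 °C to rt
Reagents that add atoms: hydrogen peroxide OO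
Why: Molybdate-catalysed peroxide oxidation of sulfide to sulfone, under which the electron-poor iodoalkene should not be epoxidised.

Step 10
Reactants: 10 (2R,4S)-2-methyl-2,4,5-tris(triethylsilyloxy)pentanal; 14 5-[(3-iodobut-3-en-1-yl)sulfonyl]-1-phenyl-1H-tetrazole
Product: 15 (4E,6R,8S)-2-iodo-6-methyl-6,8,9-tris(triethylsilyloxy)nona-1,4-diene
Conditions: KN(SiMe3)2, 14, DME, −60 °C; then 10, −60 °C to rt; AcOH quench
Reagents that add atoms: none
Why: Julia–Kocienski olefination, in which the metallated 1-phenyltetrazolyl sulfone adds to the hindered aldehyde and the adduct undergoes Smiles rearrangement with loss of SO2 and tetrazolone, the potassium counter-ion in DME and the α-branched aldehyde favouring the anti adduct and hence the E C1=C2 alkene.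

Step 11
Reactants: 15 (4E,6R,8S)-2-iodo-6-methyl-6,8,9-tris(triethylsilyloxy)nona-1,4-diene
Product: 17 (2S,4R,5E)-8-iodo-4-methyl-2,4-bis(triethylsilyloxy)nona-5,8-dienal, via alkoxysulfonium chloride 16 (not isolated)
Conditions: (COCl)2, DMSO, CH2Cl2, −78 to −30 °C; then i-Pr2NEt, −78 °C to rt
Reagents that add atoms: none
Why: Swern oxidation applied directly to a primary triethylsilyl ether, in which the chlorosulfonium salt exchanges only the unhindered primary silyl group for the alkoxysulfonium ion that the amine base collapses to the C7 aldehyde, leaving the secondary and tertiary silyl ethers and the C8 centre intact at low temperature.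

Step 12
Reactants: 17 (2S,4R,5E)-8-iodo-4-methyl-2,4-bis(triethylsilyloxy)nona-5,8-dienal; 18 methyl acrylate
Product: 19 methyl (4S,6R,7E)-3-hydroxy-10-iodo-6-methyl-2-methylidene-4,6-bis(triethylsilyloxy)undeca-7,10-dienoate (C3 epimers)
Conditions: DABCO (1 equiv), neat 18 (20 equiv), MeOH (2 equiv), 20 °C
Reagents that add atoms: none
Why: Morita–Baylis–Hillman reaction, in which the DABCO–acrylate zwitterion adds to the inductively activated α-silyloxy aldehyde to form C7–C11, the new C7 carbinol centre being formed without control, which is of no consequence because C7 becomes sp2 in step 13.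

Step 13
Reactants: 19 methyl (4S,6R,7E)-3-hydroxy-10-iodo-6-methyl-2-methylidene-4,6-bis(triethylsilyloxy)undeca-7,10-dienoate
Product: 21 methyl (2Z,4S,6R,7E)-2-(bromomethyl)-10-iodo-6-methyl-4,6-bis(triethylsilyloxy)undeca-2,7,10-trienoate, via mesylate 20 (not isolated)
Conditions: MsCl, Et3N, CH2Cl2, −20 °C; then LiBr, THF, 0 °C to rt
Reagents that add atoms: lithium bromide [Li+].[Br-]
Why: Mesylation followed by SN2' attack of bromide at C13 transposes the alkene to C7=C11 and should give the thermodynamically preferred Z-2-(bromomethyl)enoate (ester trans to C8), the geometry with C13 and C8 cis that the later five-centre transition state requires.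

Step 14
Reactants: 21 methyl (2Z,4S,6R,7E)-2-(bromomethyl)-10-iodo-6-methyl-4,6-bis(triethylsilyloxy)undeca-2,7,10-trienoate; 22 ethylene glycol
Product: 23 methyl (2E,4S,6R,7E)-2-[(2-hydroxyethoxy)methyl]-10-iodo-6-methyl-4,6-bis(triethylsilyloxy)undeca-2,7,10-trienoate
Conditions: Ag2O, 22 (10 equiv), 4 Å molecular sieves, MeCN, rt, dark
Reagents that add atoms: none
Why: Silver-assisted Williamson-type etherification, in which the diol (in excess to ensure mono-alkylation) attacks the unhindered primary allylic carbon C13 by SN2 in preference to the C7 terminus shielded by the C8 silyl ether, so the conjugated alkene and its geometry are kept.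

Step 15
Reactants: 23 methyl (2E,4S,6R,7E)-2-[(2-hydroxyethoxy)methyl]-10-iodo-6-methyl-4,6-bis(triethylsilyloxy)undeca-2,7,10-trienoate
Product: 24 methyl (2E,4S,6R,7E)-10-iodo-6-methyl-2-[(2-oxoethoxy)methyl]-4,6-bis(triethylsilyloxy)undeca-2,7,10-trienoate
Conditions: Dess–Martin periodinane, pyridine, CH2Cl2, 0 °C
Reagents that add atoms: none
Why: Dess–Martin oxidation of the primary alcohol under pyridine buffering gives the alkoxyacetaldehyde (C5) without cleaving silyl ethers or touching the iodoalkene.

Step 16
Reactants: 24 methyl (2E,4S,6R,7E)-10-iodo-6-methyl-2-[(2-oxoethoxy)methyl]-4,6-bis(triethylsilyloxy)undeca-2,7,10-trienoate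
Product: 25 methyl (3E,5S,7R,8E)-12-hydroxy-7-methyl-11-methylidene-5,7-bis(triethylsilyloxy)-1-oxacyclotrideca-3,8-diene-3-carboxylate (C12 epimers)
Conditions: CrCl2 (10 equiv), NiCl2 (5 mol%), DMSO/THF 3:1, rt, 2 mM (slow addition of 24)
Reagents that add atoms: none
Why: Intramolecular Nozaki–Hiyama–Kishi coupling, in which NiCl2-catalysed oxidative addition into the C4–I bond, transmetalation to chromium and chemoselective addition to the C5 aldehyde close the thirteen-membered ring under high dilution, the new C5 carbinol centre forming as a mixture that converges in step 17.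

Step 17
Reactants: 25 methyl (3E,5S,7R,8E)-12-hydroxy-7-methyl-11-methylidene-5,7-bis(triethylsilyloxy)-1-oxacyclotrideca-3,8-diene-3-carboxylate
Product: 26 methyl (3E,5S,7R,8E)-7-methyl-11-methylidene-12-oxo-5,7-bis(triethylsilyloxy)-1-oxacyclotrideca-3,8-diene-3-carboxylate
Conditions: Dess–Martin periodinane, pyridine, CH2Cl2, 0 °C; used at once
Reagents that add atoms: none
Why: Dess–Martin oxidation of the allylic alcohol gives the α-methylene ketone under non-basic conditions, so the base-sensitive α-allyloxy enone is made only immediately before use.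

Step 18
Reactants: 26 methyl (3E,5S,7R,8E)-7-methyl-11-methylidene-12-oxo-5,7-bis(triethylsilyloxy)-1-oxacyclotrideca-3,8-diene-3-carboxylate
Product: 29 (6βH,7αH)-5-oxo-8α,10α-bis(triethylsilyloxy)germacra-1(2)E,4(15),11(13)-trien-12,6α-olide, via lithium enolate 27 (not isolated), via lithium alkoxide 28 (not isolated)
Conditions: LiN(SiMe3)2 (1.1 equiv), THF, 2 mM, −78 to −20 °C; AcOH quench at −78 °C
Reagents that add atoms: none
Why: Proposed new method: LiN(SiMe3)2 removes one of the C6 protons (the only enolisable ketone α-position, C4 being sp2) to give the chelated lithium Z-enolate 27, whose C6 terminus bonds to C7 through a five-centre envelope while the O–C13 bond breaks, a [2,3]-sigmatropic (Wittig-type) shift that can equally be viewed as intramolecular conjugate addition to the C12 acrylate with loss of the β-alkoxide, and that contracts the thirteen-membered ether to the ten-membered carbocycle. The closest known reaction types are [2,3]-Wittig ring contractions of thirteen-membered diallylic ethers to cyclodecenols and enolate [2,3]-Wittig shifts of open-chain α-allyloxy ketones; the two have not been combined on an ester-bearing allyl unit inside a macrocycle. The carbocycle closes transannularly by C6–C7 bond formation within the five-membered cyclic transition state, and the γ-lactone then closes by 5-exo-trig acyl substitution of the freed C6 lithium alkoxide 28 on the C12 methyl ester with loss of methoxide. C7 is controlled by the adjacent C8 centre, since 1,3-allylic strain against C13H2 keeps H8 in the alkene plane and the enolate adds anti to the C8–O bond on the face that carries C9, which for the 8S ether gives 7S; C6 is controlled by the ring, because with C6 and C9 on the same face only the arrangement with C5 anti to C8 (enolate oxygen turned towards the ester carbonyl and bridged to it by lithium) lets the C4–C3–C2–C1–C10 bridge span the forming bond, and this arrangement leads to the trans-fused lactone. The step needs C6–C7 bonding in preference to the oxyanion-accelerated [3,3] shift through C5 and to intermolecular Michael addition, which the lithium counter-ion, the low temperature, high dilution and the electron-poor C7 terminus are expected to secure. Should some cis-fused lactone form, C6 remains epimerisable α to the C5 ketone.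

Step 19
Reactants: 29 (6βH,7αH)-5-oxo-8α,10α-bis(triethylsilyloxy)germacra-1(2)E,4(15),11(13)-trien-12,6α-olide
Product: 30 (6βH,7αH)-5β-hydroxy-8α,10α-bis(triethylsilyloxy)germacra-1(2)E,4(15),11(13)-trien-12,6α-olide
Conditions: NaBH4, CeCl3·7H2O, MeOH/THF, −78 °C
Reagents that add atoms: none
Why: Luche reduction, in which CeCl3 in methanol directs borohydride to 1,2-addition at the C5 ketone and should spare the α-methylene lactone at −78 °C, the new C5 centre being set by Felkin–Anh control from C6 with hydride approaching from the ring periphery anti to the electron-withdrawing C6–O bond to give the 5,6-syn (5β) alcohol.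

Step 20
Reactants: 30 (6βH,7αH)-5β-hydroxy-8α,10α-bis(triethylsilyloxy)germacra-1(2)E,4(15),11(13)-trien-12,6α-olide
Product: 31 (6βH,7αH)-5β-acetoxy-8α,10α-bis(triethylsilyloxy)germacra-1(2)E,4(15),11(13)-trien-12,6α-olide
Conditions: Ac2O, pyridine, DMAP (cat.), CH2Cl2, 0 °C to rt
Reagents that add atoms: acetic anhydride CC(=O)OC(C)=O
Why: DMAP-catalysed acylation of the secondary allylic C5 alcohol with acetic anhydride, no other free hydroxyl being present.

Step 21
Reactants: 31 (6βH,7αH)-5β-acetoxy-8α,10α-bis(triethylsilyloxy)germacra-1(2)E,4(15),11(13)-trien-12,6α-olide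
Product: 32 (6βH,7αH)-5β-acetoxy-8α,10α-dihydroxygermacra-1(2)E,4(15),11(13)-trien-12,6α-olide
Conditions: HF·pyridine, pyridine, THF, 0 °C to rt
Reagents that add atoms: none
Why: Fluoride-mediated desilylation with pyridine-buffered HF·pyridine cleaves both Si–O bonds under non-basic conditions that should spare the acetate, the Michael-acceptor lactone and the tertiary allylic alcohol.

Step 22
Reactants: 32 (6βH,7αH)-5β-acetoxy-8α,10α-dihydroxygermacra-1(2)E,4(15),11(13)-trien-12,6α-olide; 33 tiglic acid
Product: 34 (5S,6S,7R,8R,10R)-5β-acetoxy-10α-hydroxy-8β-[(E)-2-methylbut-2-enoyloxy]germacra-1(2)E,4(15),11(13)-trien-12,6α-olide (CNP0323375.1)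
Conditions: PPh3, DIAD, 33 (3 equiv), toluene/THF, 0 °C to rt
Reagents that add atoms: none
Why: Mitsunobu esterification, in which the secondary C8 alcohol is activated as its alkoxyphosphonium ion and displaced by tiglate with inversion (8S to 8R), while the tertiary C10 alcohol cannot be activated and the E geometry of the acid is retained.

**Compound list**

1 | (R)-(−)-linalool | CC(C)=CCC[C@@](C)(O)C=C | starting material
2 | triethyl{[(3R)-3,7-dimethylocta-1,6-dien-3-yl]oxy}silane | CC(C)=CCC[C@@](C)(O[Si](CC)(CC)CC)C=C | intermediate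
3 | ozonide of 2 at the trisubstituted alkene (1,2,4-trioxolane, ring carbon unassigned) | CC1(C)OOC(CC[C@@](C)(O[Si](CC)(CC)CC)C=C)O1 | intermediate (not isolated)
4 | (4R)-4-methyl-4-(triethylsilyloxy)hex-5-enal | O=CCC[C@@](C)(O[Si](CC)(CC)CC)C=C | intermediate
5 | (2S,4R)-4-methyl-2-(phenylaminooxy)-4-(triethylsilyloxy)hex-5-enal | O=C[C@@H](ONc1ccccc1)C[C@@](C)(O[Si](CC)(CC)CC)C=C | intermediate (not isolated)
6 | (2S,4R)-4-methyl-2-(phenylaminooxy)-4-(triethylsilyloxy)hex-5-en-1-ol | OC[C@@H](ONc1ccccc1)C[C@@](C)(O[Si](CC)(CC)CC)C=C | intermediate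
7 | (2S,4R)-4-methyl-4-(triethylsilyloxy)hex-5-ene-1,2-diol | OC[C@@H](O)C[C@@](C)(O[Si](CC)(CC)CC)C=C | intermediate
8 | (3R,5S)-3-methyl-3,5,6-tris(triethylsilyloxy)hex-1-ene | CC[Si](CC)(CC)OC[C@@H](O[Si](CC)(CC)CC)C[C@@](C)(O[Si](CC)(CC)CC)C=C | intermediate
9 | ozonide of 8 (1,2,4-trioxolane, ring carbon unassigned) | CC[Si](CC)(CC)OC[C@@H](O[Si](CC)(CC)CC)C[C@@](C)(O[Si](CC)(CC)CC)C1OCOO1 | intermediate (not isolated)
10 | (2R,4S)-2-methyl-2,4,5-tris(triethylsilyloxy)pentanal | CC[Si](CC)(CC)OC[C@@H](O[Si](CC)(CC)CC)C[C@@](C)(O[Si](CC)(CC)CC)C=O | intermediate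
11 | but-3-yn-1-ol | C#CCCO | starting material
12 | 3-iodobut-3-en-1-ol | C=C(I)CCO | intermediate
13 | 5-[(3-iodobut-3-en-1-yl)sulfanyl]-1-phenyl-1H-tetrazole | C=C(I)CCSc1nnnn1-c1ccccc1 | intermediate
14 | 5-[(3-iodobut-3-en-1-yl)sulfonyl]-1-phenyl-1H-tetrazole | C=C(I)CCS(=O)(=O)c1nnnn1-c1ccccc1 | intermediate
15 | (4E,6R,8S)-2-iodo-6-methyl-6,8,9-tris(triethylsilyloxy)nona-1,4-diene | CC[Si](CC)(CC)OC[C@@H](O[Si](CC)(CC)CC)C[C@@](C)(O[Si](CC)(CC)CC)/C=C/CC(I)=C | intermediate
16 | dimethyl(alkoxy)sulfonium chloride of the primary oxygen of 15 | C[S+](C)OC[C@@H](O[Si](CC)(CC)CC)C[C@@](C)(O[Si](CC)(CC)CC)/C=C/CC(I)=C.[Cl-] | intermediate (not isolated)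
17 | (2S,4R,5E)-8-iodo-4-methyl-2,4-bis(triethylsilyloxy)nona-5,8-dienal | O=C[C@@H](O[Si](CC)(CC)CC)C[C@@](C)(O[Si](CC)(CC)CC)/C=C/CC(I)=C | intermediate
18 | methyl acrylate | C=CC(=O)OC | starting material
19 | methyl (4S,6R,7E)-3-hydroxy-10-iodo-6-methyl-2-methylidene-4,6-bis(triethylsilyloxy)undeca-7,10-dienoate (C3 epimers) | C=C(C(=O)OC)C(O)[C@@H](O[Si](CC)(CC)CC)C[C@@](C)(O[Si](CC)(CC)CC)/C=C/CC(I)=C | intermediate
20 | C3 methanesulfonate of 19 | C=C(C(=O)OC)C(OS(C)(=O)=O)[C@@H](O[Si](CC)(CC)CC)C[C@@](C)(O[Si](CC)(CC)CC)/C=C/CC(I)=C | intermediate (not isolated)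
21 | methyl (2Z,4S,6R,7E)-2-(bromomethyl)-10-iodo-6-methyl-4,6-bis(triethylsilyloxy)undeca-2,7,10-trienoate | COC(=O)/C(CBr)=C/[C@@H](O[Si](CC)(CC)CC)C[C@@](C)(O[Si](CC)(CC)CC)/C=C/CC(I)=C | intermediate
22 | ethylene glycol | OCCO | starting material
23 | methyl (2E,4S,6R,7E)-2-[(2-hydroxyethoxy)methyl]-10-iodo-6-methyl-4,6-bis(triethylsilyloxy)undeca-2,7,10-trienoate | COC(=O)/C(COCCO)=C/[C@@H](O[Si](CC)(CC)CC)C[C@@](C)(O[Si](CC)(CC)CC)/C=C/CC(I)=C | intermediate
24 | methyl (2E,4S,6R,7E)-10-iodo-6-methyl-2-[(2-oxoethoxy)methyl]-4,6-bis(triethylsilyloxy)undeca-2,7,10-trienoate | COC(=O)/C(COCC=O)=C/[C@@H](O[Si](CC)(CC)CC)C[C@@](C)(O[Si](CC)(CC)CC)/C=C/CC(I)=C | intermediate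
25 | methyl (3E,5S,7R,8E)-12-hydroxy-7-methyl-11-methylidene-5,7-bis(triethylsilyloxy)-1-oxacyclotrideca-3,8-diene-3-carboxylate (C12 epimers) | COC(=O)/C1=C/[C@@H](O[Si](CC)(CC)CC)C[C@@](C)(O[Si](CC)(CC)CC)/C=C/CC(=C)C(O)COC1 | intermediate
26 | methyl (3E,5S,7R,8E)-7-methyl-11-methylidene-12-oxo-5,7-bis(triethylsilyloxy)-1-oxacyclotrideca-3,8-diene-3-carboxylate (key-step precursor) | COC(=O)/C1=C/[C@@H](O[Si](CC)(CC)CC)C[C@@](C)(O[Si](CC)(CC)CC)/C=C/CC(=C)C(=O)COC1 | intermediate
27 | lithium Z-enolate of 26 (C5=C6) | COC(=O)/C1=C/[C@@H](O[Si](CC)(CC)CC)C[C@@](C)(O[Si](CC)(CC)CC)/C=C/CC(=C)/C(O[Li])=C/OC1 | intermediate (not isolated)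
28 | lithium C6 alkoxide of the ring-contracted ten-membered 5-oxo 12-methyl ester | C=C(C(=O)OC)[C@@H]1[C@@H](O[Si](CC)(CC)CC)C[C@@](C)(O[Si](CC)(CC)CC)/C=C/CC(=C)C(=O)[C@H]1O[Li] | intermediate (not isolated)
29 | (6βH,7αH)-5-oxo-8α,10α-bis(triethylsilyloxy)germacra-1(2)E,4(15),11(13)-trien-12,6α-olide (key-step product) | C=C1C(=O)O[C@H]2[C@H]1[C@@H](O[Si](CC)(CC)CC)C[C@@](C)(O[Si](CC)(CC)CC)/C=C/CC(=C)C2=O | intermediate
30 | (6βH,7αH)-5β-hydroxy-8α,10α-bis(triethylsilyloxy)germacra-1(2)E,4(15),11(13)-trien-12,6α-olide | C=C1C(=O)O[C@H]2[C@H]1[C@@H](O[Si](CC)(CC)CC)C[C@@](C)(O[Si](CC)(CC)CC)/C=C/CC(=C)[C@@H]2O | intermediate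
31 | (6βH,7αH)-5β-acetoxy-8α,10α-bis(triethylsilyloxy)germacra-1(2)E,4(15),11(13)-trien-12,6α-olide | C=C1C(=O)O[C@H]2[C@H]1[C@@H](O[Si](CC)(CC)CC)C[C@@](C)(O[Si](CC)(CC)CC)/C=C/CC(=C)[C@@H]2OC(C)=O | intermediate
32 | (6βH,7αH)-5β-acetoxy-8α,10α-dihydroxygermacra-1(2)E,4(15),11(13)-trien-12,6α-olide | C=C1C(=O)O[C@H]2[C@H]1[C@@H](O)C[C@@](C)(O)/C=C/CC(=C)[C@@H]2OC(C)=O | intermediate
33 | tiglic acid, (E)-2-methylbut-2-enoic acid | C/C=C(\C)C(=O)O | starting material
34 | (5S,6S,7R,8R,10R)-5β-acetoxy-10α-hydroxy-8β-[(E)-2-methylbut-2-enoyloxy]germacra-1(2)E,4(15),11(13)-trien-12,6α-olide, CNP0323375.1 | C=C1C(=O)O[C@H]2[C@H]1[C@H](OC(=O)/C(C)=C/C)C[C@@](C)(O)/C=C/CC(=C)[C@@H]2OC(C)=O | target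

**Step count and risks**

Total step count: 22. Longest linear sequence: 19 steps (steps 1–6 and 10–22; steps 7–9 prepare sulfone 14).

The three steps most likely to fail:

1. Step 18 (ring contraction and lactonisation). The enolate may add to the other face of C7 if the macrocycle overrides the local C8 control. It may also divert into the [3,3] pathway through C5 or into intermolecular Michael oligomerisation, and the amide base or released methoxide may add to the exocyclic enone.
   Fallback, setting out from allylic bromide 21 and rejoining at ketone 29: the C6–C7 bond is made intermolecularly by a Barbier allylation of 2-[(4-methoxybenzyl)oxy]acetaldehyde with 21 (In powder, THF/H2O; the iodoalkene is inert). Allylic transposition and lactonisation on work-up give the α-methylene-γ-lactone 4-methoxybenzyl ether F1. Buffered DDQ gives the primary alcohol F2, and Dess–Martin oxidation gives the aldehyde F3. Intramolecular Nozaki–Hiyama–Kishi coupling (CrCl2, catalytic NiCl2, DMSO, high dilution) closes the ten-membered ring at C4–C5 to the hydroxy lactone F4. Dess–Martin oxidation of F4 gives the C5 ketone, whose C6 centre, whatever the Barbier step delivered, is equilibrated with a catalytic amidine base to the trans-fused 29.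

2. Step 22 (Mitsunobu inversion with tiglic acid). The hindered C8 hydroxyl may not be activated by the betaine with so weak an acid, the alkoxyphosphonium ion may eliminate towards C7 or C9 instead of being displaced, and the free 8-hydroxyl may translactonise onto C12.
   Fallback, setting out from diol 32 and rejoining at target 34: the secondary alcohol is sulfonylated selectively (Tf2O, pyridine, CH2Cl2, −40 °C; the tertiary C10 alcohol does not react) to the C8 triflate F5. This is displaced with inversion by caesium tiglate (18-crown-6, toluene, rt).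

3. Step 19 (C5 reduction). The flexible ten-membered ring may present the other carbonyl face, giving poor facial selectivity, or hydride may add in conjugate fashion to the enone or the lactone.
   Fallback, setting out from ketone 29 and rejoining at alcohol 30: substrate control is replaced by reagent control, using a Corey–Bakshi–Shibata reduction (oxazaborolidine catalyst, catecholborane, toluene, −78 °C) with the catalyst antipode that delivers hydride to the α-face of C5. No new compound is involved.

Further compounds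
F1 | step 18 | α-methylene-γ-lactone from 21 and 2-[(4-methoxybenzyl)oxy]acetaldehyde (C6 bears CH2O-4-methoxybenzyl, C6 unassigned, iodoalkene retained) | C=C1C(=O)OC(COCc2ccc(OC)cc2)[C@H]1[C@@H](O[Si](CC)(CC)CC)C[C@@](C)(O[Si](CC)(CC)CC)/C=C/CC(I)=C
F2 | step 18 | primary alcohol from F1 (C5 hydroxymethyl on C6) | C=C1C(=O)OC(CO)[C@H]1[C@@H](O[Si](CC)(CC)CC)C[C@@](C)(O[Si](CC)(CC)CC)/C=C/CC(I)=C
F3 | step 18 | C5 aldehyde from F2 | C=C1C(=O)OC(C=O)[C@H]1[C@@H](O[Si](CC)(CC)CC)C[C@@](C)(O[Si](CC)(CC)CC)/C=C/CC(I)=C
F4 | step 18 | 5-hydroxy-8α,10α-bis(triethylsilyloxy)germacra-1(2)E,4(15),11(13)-trien-12,6-olide (C5 and C6 unassigned) | C=C1C(=O)OC2[C@H]1[C@@H](O[Si](CC)(CC)CC)C[C@@](C)(O[Si](CC)(CC)CC)/C=C/CC(=C)C2O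
F5 | step 22 | C8 trifluoromethanesulfonate of 32 | C=C1C(=O)O[C@H]2[C@H]1[C@@H](OS(=O)(=O)C(F)(F)F)C[C@@](C)(O)/C=C/CC(=C)[C@@H]2OC(C)=O
F0 | step 19 | none | none
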